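## Retrosynthetic overview

1. Feature: each indole has an unsubstituted benzo ring (C4–C7) joined to the pyrrole part only through C3–C3a and N1–C7a. Its C3 sits on C5 or C8 of the chromene, whose benzene ring is hexasubstituted. Each indole is therefore a plain phenyl ring plus a two-carbon nitrogen unit, and the central ring has no ortho C–H that could compete.
2. Key disconnection: both N1–C7a bonds at once, back to a 5,8-bis(2-nitro-1-phenylvinyl)chroman. Deoxygenation by CO at palladium/phenanthroline closes both pyrrole rings, with the crowded C3–C5 and C3–C8 aryl bonds already in place.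
3. Arms: the C–N bonds come from radical nitration of two 1-phenylvinyl groups, and the C5–C and C8–C bonds from a double Suzuki coupling of the 5,8-dibromochroman. The dibromide is made by electrophilic dibromination, because in a metalation sequence the second lithiation would exchange the first halogen.
4. The pyran ring comes from prenal and a vanillin-derived phenol (oxa-6π closure) and is saturated at once, so only the 1-phenylvinyl alkenes meet the NO2 radical and the reducing catalyst. DDQ restores C3=C4 after the indoles exist, and the 6-O-MOM group is then removed.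
5. Ring order: benzene ring (vanillin) → pyran ring → both pyrrole rings together (the two phenyl rings become the indole benzo rings).

Key step: step 8

Assumption: the radical nitration is not expected to control the geometry of the two trisubstituted nitroalkenes, so the dinitro compound is drawn and named as the E,E isomer (each nitro cis to phenyl, the geometry that cyclises) and the isomer mixture is taken into the key step unseparated; the target has no stereocentre and no axial descriptor, so nothing else stereochemical has to be set.

## Route

Step 1
Reactants: 1 vanillin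
Product: 2 MOM-vanillin (3-methoxy-4-(methoxymethoxy)benzaldehyde)
Conditions: MOMCl (1.3 equiv), K2CO3 (2 equiv), acetone, 0 °C to rt
Reagents that add atoms: chloromethyl methyl ether (MOMCl), COCCl
Why: Williamson-type O-alkylation of the acidic vanillin phenoxide with the reactive α-chloro ether gives an acetal ether that survives base, palladium and oxidants and keeps the ring activated for the later bromination.

Step 2
Reactants: 2 MOM-vanillin
Product: 4 3-methoxy-4-(methoxymethoxy)phenol, via aryl formate 3 (not isolated)
Conditions: mCPBA (1.3 equiv), CH2Cl2, 0 °C to rt; NaHCO3 wash; then K2CO3 (0.2 equiv), MeOH, rt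
Reagents that add atoms: meta-chloroperoxybenzoic acid (mCPBA), O=C(OO)c1cccc(Cl)c1
Why: Baeyer–Villiger oxidation of an electron-rich benzaldehyde proceeds with aryl migration to the formate, and base-catalysed transesterification with methanol frees the phenol without touching the MOM acetal.

Step 3
Reactants: 4 3-methoxy-4-(methoxymethoxy)phenol; 5 prenal (3-methylbut-2-enal)
Product: 7 MOM-chromene (7-methoxy-6-(methoxymethoxy)-2,2-dimethyl-2H-chromene), via o-quinone methide 6 (not isolated)
Conditions: PhB(OH)2 (1.0 equiv), AcOH (0.3 equiv), toluene, reflux, Dean–Stark, N2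
Reagents that add atoms: none
Why: Phenylboronic acid-mediated ortho-condensation of a phenol with an enal takes place at the less hindered ortho carbon, which is also para to the methoxy group, and the resulting o-quinone methide closes the 2,2-dimethyl-2H-pyran ring by oxa-6π electrocyclisation.

Step 4
Reactants: 7 MOM-chromene
Product: 8 MOM-chroman (7-methoxy-6-(methoxymethoxy)-2,2-dimethylchroman)
Conditions: H2 (1 atm), Pd/C (10 wt %), EtOAc, rt
Reagents that add atoms: none
Why: Catalytic hydrogenation of the styrene-type C3=C4 bond is fast under mild conditions and leaves the aryl ethers and the MOM acetal unchanged, so that later only the 1-phenylvinyl alkenes are present when the nitrating radical is generated.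

Step 5
Reactants: 8 MOM-chroman
Product: 9 dibromide (5,8-dibromo-7-methoxy-6-(methoxymethoxy)-2,2-dimethylchroman)
Conditions: NBS (2.2 equiv), MeCN, 0 °C to rt, dark
Reagents that add atoms: N-bromosuccinimide (NBS), O=C1CCC(=O)N1Br
Why: Electrophilic aromatic bromination should fill the only two ring C–H positions, since C8 is ortho to O1 and 7-OMe and C5 is ortho to 6-OMOM and the C4 alkyl group, while the neutral succinimide by-product spares the MOM group and no organolithium ever meets an aryl halide.

Step 6
Reactants: 9 dibromide; 10 1-phenylvinylboronic acid pinacol ester (two units incorporated)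
Product: 11 bis(styrenyl)chroman (7-methoxy-6-(methoxymethoxy)-2,2-dimethyl-5,8-bis(1-phenylvinyl)chroman)
Conditions: 10 (3 equiv), Pd(OAc)2 (5 mol %), SPhos (10 mol %), K3PO4 (5 equiv), toluene/H2O (10:1), 100 °C
Reagents that add atoms: none
Why: Double Suzuki–Miyaura coupling with a bulky, electron-rich biarylphosphine is suited to oxidative addition and reductive elimination at di-ortho-substituted, electron-rich aryl bromides, and the excess boronate covers protodeboronation.

Step 7
Reactants: 11 bis(styrenyl)chroman
Product: 12 dinitro compound (7-methoxy-6-(methoxymethoxy)-2,2-dimethyl-5,8-bis[(E)-2-nitro-1-phenylvinyl]chroman)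
Conditions: AgNO2 (6 equiv), TEMPO (0.8 equiv), 4 Å MS, ClCH2CH2Cl, 70 °C
Reagents that add atoms: silver nitrite (AgNO2), [Ag+].[O-]N=O
Why: In this radical alkene nitration the NO2 radical adds to each terminal CH2 to give a tertiary diaryl-stabilised radical, from which TEMPO removes the adjacent hydrogen, and the hexasubstituted ring offers no C–H for ring nitration.

Step 8
Reactants: 12 dinitro compound
Product: 13 bis(indolyl)chroman (3,3'-[7-methoxy-6-(methoxymethoxy)-2,2-dimethylchroman-5,8-diyl]bis(1H-indole), that is 3,4-dihydrokumbicin C 6-O-MOM ether)
Conditions: PdCl2(CH3CN)2 (5 mol %), 1,10-phenanthroline (20 mol %), Et3N (0.5 equiv), CO (10 bar), CH3CN, 140 °C, autoclave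
Reagents that add atoms: none
Why: CO and Et3N reduce the divalent precatalyst to a zerovalent palladium–phenanthroline species, which transfers an electron to each nitroalkene and removes one oxygen as CO2 to reach the nitrosoalkene level; the nitroso nitrogen then bonds to the ortho carbon of the phenyl ring lying cis to it, a hydrogen shift restores aromaticity at the N-hydroxyindole level, and a second CO removes the last oxygen. The closest known reaction type is the palladium/phenanthroline-catalysed reductive cyclisation of 2-nitro-1,1-diarylethenes (α-aryl-β-nitrostyrenes) with CO or formate esters to 3-arylindoles, run here on two arms of one molecule. Each pyrrole ring closes in the same mode, a five-membered 1,5-electrocyclisation of the O=N–Cβ=Cα–C(ipso)=C(ortho) array (formally 5-endo-trig) that forms N1–C7a, while Cα, already bonded to chroman C5 or C8, becomes indole C3. No stereocentre is created. The step needs site selectivity in the C–H amination, and the substrate secures it because the four central-ring atoms ortho to the arms (C4a, C6, C7 and C8a) all carry substituents, so only a phenyl ortho C–H can be replaced, and the two ortho positions of each phenyl are equivalent. An arm whose nitro group faces the central ring should still converge, because rotation about Cα–Cβ in the nitroalkene radical anion, reversible conjugate addition of Et3N at 140 °C, or passage through a 2,2-diaryl-2H-azirine erases the alkene geometry before the irreversible aromatisation.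

Step 9
Reactants: 13 bis(indolyl)chroman
Product: 14 kumbicin C 6-O-MOM ether (3,3'-[7-methoxy-6-(methoxymethoxy)-2,2-dimethyl-2H-chromene-5,8-diyl]bis(1H-indole))
Conditions: DDQ (1.3 equiv), 1,4-dioxane, 100 °C
Reagents that add atoms: none
Why: In this DDQ dehydrogenation of a chroman, hydride abstraction from C4 gives a benzylic cation stabilised by O1 (ortho, through C8a) and by the 7-methoxy group (para to C4a), loss of H3 gives the 2H-chromene, the 3-arylindoles have no C–H next to C3 for the quinone to attack, and the masked 6-oxygen prevents quinone formation.

Step 10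
Reactants: 14 kumbicin C 6-O-MOM ether
Product: 15 kumbicin C
Conditions: ZnBr2 (1 equiv), n-PrSH (2.2 equiv), CH2Cl2, 0 °C to rt, short contact time
Reagents that add atoms: none
Why: In this Lewis acid-assisted acetal cleavage with a soft nucleophile, ZnBr2 activates the MOM group and propanethiol carries off its CH2 unit as the dithioacetal, so there is neither a strong Brønsted acid to protonate the electron-rich chromene nor free formaldehyde to alkylate indole C2.

## Compound list

1 | vanillin | COc1cc(C=O)ccc1O | starting material
2 | 3-methoxy-4-(methoxymethoxy)benzaldehyde | COCOc1ccc(C=O)cc1OC | intermediate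
3 | 3-methoxy-4-(methoxymethoxy)phenyl formate | COCOc1ccc(OC=O)cc1OC | intermediate
4 | 3-methoxy-4-(methoxymethoxy)phenol | COCOc1ccc(O)cc1OC | intermediate
5 | prenal (3-methylbut-2-enal) | CC(C)=CC=O | starting material
6 | (6Z)-3-methoxy-4-(methoxymethoxy)-6-(3-methylbut-2-en-1-ylidene)cyclohexa-2,4-dien-1-one | O=C1C=C(OC)C(OCOC)=C/C1=C/C=C(C)C | intermediate
7 | 7-methoxy-6-(methoxymethoxy)-2,2-dimethyl-2H-chromene | COCOc1cc2C=CC(C)(C)Oc2cc1OC | intermediate
8 | 7-methoxy-6-(methoxymethoxy)-2,2-dimethylchroman | COCOc1cc2CCC(C)(C)Oc2cc1OC | intermediate
9 | 5,8-dibromo-7-methoxy-6-(methoxymethoxy)-2,2-dimethylchroman | COCOc1c(Br)c2CCC(C)(C)Oc2c(Br)c1OC | intermediate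
10 | 1-phenylvinylboronic acid pinacol ester | C=C(c1ccccc1)B1OC(C)(C)C(C)(C)O1 | starting material
11 | 7-methoxy-6-(methoxymethoxy)-2,2-dimethyl-5,8-bis(1-phenylvinyl)chroman | COCOc1c(C(=C)c2ccccc2)c2CCC(C)(C)Oc2c(C(=C)c2ccccc2)c1OC | intermediate
12 | 7-methoxy-6-(methoxymethoxy)-2,2-dimethyl-5,8-bis[(E)-2-nitro-1-phenylvinyl]chroman | COCOc1c(OC)c(/C(c2ccccc2)=C/[N+](=O)[O-])c2OC(C)(C)CCc2c1/C(c1ccccc1)=C/[N+](=O)[O-] | intermediate
13 | 3,3'-[7-methoxy-6-(methoxymethoxy)-2,2-dimethylchroman-5,8-diyl]bis(1H-indole) | COCOc1c(OC)c(-c2c[nH]c3ccccc23)c2OC(C)(C)CCc2c1-c1c[nH]c2ccccc12 | intermediate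
14 | 3,3'-[7-methoxy-6-(methoxymethoxy)-2,2-dimethyl-2H-chromene-5,8-diyl]bis(1H-indole) | COCOc1c(OC)c(-c2c[nH]c3ccccc23)c2OC(C)(C)C=Cc2c1-c1c[nH]c2ccccc12 | intermediate
15 | kumbicin C (5,8-di(1H-indol-3-yl)-7-methoxy-2,2-dimethyl-2H-chromen-6-ol) | COc1c(O)c(-c2c[nH]c3ccccc23)c2c(c1-c1c[nH]c3ccccc13)OC(C)(C)C=C2 | target

Total step count: 10
Longest linear sequence: 10 steps, from vanillin 1 to kumbicin C 15 (prenal 5 and boronate 10 enter as purchased).

## Steps most likely to fail

**Step 8.**
- One arm may close while the other stalls.
- Arms whose nitro group faces the central ring may equilibrate too slowly.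
- The nitroso stage may be reduced further to the enamine level and hydrolyse.
- The nitroalkene may oligomerise under base at 140 °C.

The fallback brings the indoles in ready-made and forms the aryl–indole bonds by cross-coupling. It sets out from dibromide 9. A double Suzuki–Miyaura coupling is run with commercial 1-(phenylsulfonyl)indol-3-ylboronic acid pinacol ester (Pd(OAc)2, SPhos, K3PO4, toluene/H2O, 100 °C). It should give 7-methoxy-6-(methoxymethoxy)-2,2-dimethyl-5,8-bis[1-(phenylsulfonyl)-1H-indol-3-yl]chroman F1. Cleavage of both sulfonamides with NaOH in MeOH/THF at reflux returns to the route at 13.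

**Step 9.**
- Electron transfer from the indole rings may outrun hydride loss from C4. N–H deprotonation, coupling at indole C2 or addition of the reduced quinone would follow.
- The electron-rich product may be oxidised further.

The fallback makes both heterocycles electron-poor before the oxidation, so that C4–H is the only site open to the quinone. It sets out from 13. Boc2O with catalytic DMAP in MeCN should give di-tert-butyl 3,3'-[7-methoxy-6-(methoxymethoxy)-2,2-dimethylchroman-5,8-diyl]bis(1H-indole-1-carboxylate) F2. DDQ in refluxing dioxane should then give di-tert-butyl 3,3'-[7-methoxy-6-(methoxymethoxy)-2,2-dimethyl-2H-chromene-5,8-diyl]bis(1H-indole-1-carboxylate) F3. Methanolysis of both indole carbamates (K2CO3, MeOH, reflux) returns to the route at 14.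

**Step 6.**
- Oxidative addition and transmetalation at the di-ortho-substituted C5 and C8 may be slow, so the reaction could stop after one coupling.
- The boronate may be lost by protodeboronation, or the second bromide by hydrodebromination.

The fallback is a Barluenga-type coupling, which replaces the hindered transmetalation by carbene migratory insertion. It sets out from 9 and uses commercial acetophenone N-tosylhydrazone (Pd2(dba)3, XPhos, LiOt-Bu, 1,4-dioxane, 100 °C). The diazo compound formed in the flask gives a palladium carbene. The aryl group migrates to it, and β-hydride elimination delivers each 1,1-diarylethene unit. The fallback comes back to the route directly at 11 and makes no new compound (F0).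

## Further compounds

F1 | step 8 | 7-methoxy-6-(methoxymethoxy)-2,2-dimethyl-5,8-bis[1-(phenylsulfonyl)-1H-indol-3-yl]chroman | COCOc1c(OC)c(-c2cn(S(=O)(=O)c3ccccc3)c3ccccc23)c2OC(C)(C)CCc2c1-c1cn(S(=O)(=O)c2ccccc2)c2ccccc12
F2 | step 9 | di-tert-butyl 3,3'-[7-methoxy-6-(methoxymethoxy)-2,2-dimethylchroman-5,8-diyl]bis(1H-indole-1-carboxylate) | COCOc1c(OC)c(-c2cn(C(=O)OC(C)(C)C)c3ccccc23)c2OC(C)(C)CCc2c1-c1cn(C(=O)OC(C)(C)C)c2ccccc12
F3 | step 9 | di-tert-butyl 3,3'-[7-methoxy-6-(methoxymethoxy)-2,2-dimethyl-2H-chromene-5,8-diyl]bis(1H-indole-1-carboxylate) | COCOc1c(OC)c(-c2cn(C(=O)OC(C)(C)C)c3ccccc23)c2OC(C)(C)C=Cc2c1-c1cn(C(=O)OC(C)(C)C)c2ccccc12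
F0 | step 6 | none | none
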